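The route rests on disconnecting the trans-fused decalin at C5–C10 and C8–C9, so that ring A and ring B arise together from an acyclic trienoate in one thermal intramolecular Diels–Alder reaction. The step exploits the quaternary C10 (bearing the C20 methyl) flanked by tertiary C5 and C9: an (E)-β-methyl enoate (C11, C9, C10) is linked through the C1–C4 tether, which carries the C2 silyl ether and the C4 gem-dimethyl group, to a C5–C8 silyloxydiene. The single C2 stereocentre thereby sets C5, C9 and C10. The C7 enol ether is afterwards converted into the C7–C8 alkene, and C13 is installed by a reagent-controlled epoxidation of a coupled side chain.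

Key step: step 6

Remark: positions are given in labdane numbering (ring A C1–C5 and C10, ring B C5–C10, side chain C11–C16, C17 on C8, C20 on C10); the (S,S)-bisphosphoramide of step 4 and the (4R)-auxiliary of its fallback are assumed to direct attack to the Si face of the aldehyde, the antipode being used if the sense proves reversed.

Step 1
Reactants: 1 2,2-dimethylpent-4-enal; 2 diethyl (2-oxobutyl)phosphonate
Product: 3 (4E)-6,6-dimethylnona-4,8-dien-3-one
Conditions: Ba(OH)2·8H2O, THF/H2O (40:1), rt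
Reagents that add atoms: none
Why: Horner–Wadsworth–Emmons olefination of the non-enolisable, α-quaternary aldehyde with the stabilised β-ketophosphonate should give the (E)-enone, the mild hydroxide protocol being suited to hindered aldehydes.

Step 2
Reactants: 3 (4E)-6,6-dimethylnona-4,8-dien-3-one
Product: 5 (4E)-3,3-dimethyl-6-oxooct-4-enal, via ozonide 4 (not isolated)
Conditions: O3, CH2Cl2, −78 °C, Sudan Red 7B as end-point indicator; then PPh3, −78 °C to rt
Reagents that add atoms: ozone, [O-][O+]=O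
Why: In this ozonolysis with reductive work-up the electrophilic ozone should consume the electron-rich monosubstituted alkene well before the electron-poor enone double bond, which is also shielded by the adjacent quaternary carbon, and the dye marks the end-point.

Step 3
Reactants: 6 methyl 3-methylbut-2-enoate
Product: 8 tert-butyl[(1-methoxy-3-methylbuta-1,3-dien-1-yl)oxy]dimethylsilane, via lithium dienolate 7 (not isolated)
Conditions: LiN(i-Pr)2, THF, −78 °C; then t-BuMe2SiCl, DMPU, −78 °C to rt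
Reagents that add atoms: tert-butyl(chloro)dimethylsilane, CC(C)(C)[Si](C)(C)Cl
Why: γ-Deprotonation of the senecioate and O-silylation of the extended enolate is the standard preparation of the silyl dienolate needed for a vinylogous Mukaiyama aldol reaction.

Step 4
Reactants: 5 (4E)-3,3-dimethyl-6-oxooct-4-enal; 8 tert-butyl[(1-methoxy-3-methylbuta-1,3-dien-1-yl)oxy]dimethylsilane
Product: 10 methyl (2E,5S,8E)-5-hydroxy-3,7,7-trimethyl-10-oxododeca-2,8-dienoate, via trichlorosilyl aldolate 9 (not isolated)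
Conditions: SiCl4, (S,S)-binaphthyldiamine-derived bisphosphoramide (5 mol %), i-Pr2NEt (cat.), CH2Cl2, −78 °C; then aq. NaHCO3
Reagents that add atoms: none
Why: In this catalytic asymmetric vinylogous Mukaiyama aldol addition the Lewis-base-bound chlorosilyl cation activates only the aldehyde, the dienolate reacts at its γ-carbon to give the (E)-enoate, and Si-face attack under catalyst control sets the C2 carbinol as S.

Step 5
Reactants: 10 methyl (2E,5S,8E)-5-hydroxy-3,7,7-trimethyl-10-oxododeca-2,8-dienoate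
Product: 12 methyl (2E,5S,8E,10Z)-5,10-bis[(tert-butyldimethylsilyl)oxy]-3,7,7-trimethyldodeca-2,8,10-trienoate, via mono-silyl ether 11 (not isolated)
Conditions: t-BuMe2SiOTf (2.5 equiv), Et3N, CH2Cl2, −78 °C to 0 °C
Reagents that add atoms: tert-butyldimethylsilyl trifluoromethanesulfonate, CC(C)(C)[Si](C)(C)OS(=O)(=O)C(F)(F)F
Why: Silyl triflate/amine silylation caps the C2 alcohol and then enolises the ethyl ketone softly to the 2-silyloxydiene, whose (Z)-geometry (C17 methyl outside the diene) is the usual outcome for vinyl ethyl ketones, so one silyl group serves as both protecting and activating group.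

Step 6
Reactants: 12 methyl (2E,5S,8E,10Z)-5,10-bis[(tert-butyldimethylsilyl)oxy]-3,7,7-trimethyldodeca-2,8,10-trienoate
Product: 13 methyl (1R,2S,4aR,7R,8aR)-3,7-bis[(tert-butyldimethylsilyl)oxy]-2,5,5,8a-tetramethyl-1,2,4a,5,6,7,8,8a-octahydronaphthalene-1-carboxylate
Conditions: PhMe (0.01 M), 2,6-di-tert-butyl-4-methylphenol (cat.), Et3N (cat.), base-washed sealed tube, 180 °C
Reagents that add atoms: none
Why: A concerted, asynchronous suprafacial [4+2] cycloaddition joins C5–C10 and C8–C9; the closest known reaction type is the thermal type 1 intramolecular Diels–Alder reaction of 1,7,9-decatrienoates to trans-fused octalins with an angular methyl group. Ring B closes as the new cyclohexene, and ring A closes in the fused (not bridged) mode from the C1–C4 tether held in a chair. C5 and C10 follow from the diene face, fixed because the C2 silyl ether sits equatorial in that chair (axial it would be syn-diaxial to a C4 methyl and to C20); C9 follows from the (E)-enoate geometry, which keeps C11 cis to C20, and C8 from the (Z)-enol ether combined with the endo ester. The step needs endo over exo selectivity (trans fusion) and one diene face; the endo preference rests on secondary overlap of the ester and on the C10 methyl, which should disfavour the cis-fused transition state, while the C4 gem-dimethyl group populates the reactive conformer. Because the silyloxy group polarises the diene towards C8 whereas the tether forces C8 onto the ester α-carbon, the reaction relies on heat and not on a Lewis acid, and the amine and inhibitor protect the enol ether.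

Step 7
Reactants: 13 methyl (1R,2S,4aR,7R,8aR)-3,7-bis[(tert-butyldimethylsilyl)oxy]-2,5,5,8a-tetramethyl-1,2,4a,5,6,7,8,8a-octahydronaphthalene-1-carboxylate
Product: 15 methyl (1R,2R,4aR,7R,8aR)-7-[(tert-butyldimethylsilyl)oxy]-2,5,5,8a-tetramethyl-3-oxodecahydronaphthalene-1-carboxylate, via C8-axial ketone 14 (not isolated)
Conditions: Bu4NF trihydrate (1.05 equiv), THF, −20 °C to 0 °C
Reagents that add atoms: none
Why: Fluoride cleaves the silyl enol ether far faster than the secondary alkyl silyl ether, and the basic medium should epimerise C8 so that its methyl becomes equatorial, relieving the syn-diaxial clash with C20 (desilylation followed by thermodynamic epimerisation; C8 becomes sp2 in step 8 in any case).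

Step 8
Reactants: 15 methyl (1R,2R,4aR,7R,8aR)-7-[(tert-butyldimethylsilyl)oxy]-2,5,5,8a-tetramethyl-3-oxodecahydronaphthalene-1-carboxylate
Product: 16 methyl (1S,4aR,7R,8aR)-7-[(tert-butyldimethylsilyl)oxy]-2,5,5,8a-tetramethyl-3-{[(trifluoromethyl)sulfonyl]oxy}-1,4,4a,5,6,7,8,8a-octahydronaphthalene-1-carboxylate
Conditions: Tf2O, 2,6-di-tert-butyl-4-methylpyridine, CH2Cl2, 0 °C to rt
Reagents that add atoms: trifluoromethanesulfonic anhydride, O=S(=O)(OS(=O)(=O)C(F)(F)F)C(F)(F)F
Why: O-Triflation of a ketone with triflic anhydride and a hindered pyridine runs under thermodynamic control and should favour the more substituted C7–C8 enol triflate, the axial H8 being aligned for loss.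

Step 9
Reactants: 16 methyl (1S,4aR,7R,8aR)-7-[(tert-butyldimethylsilyl)oxy]-2,5,5,8a-tetramethyl-3-{[(trifluoromethyl)sulfonyl]oxy}-1,4,4a,5,6,7,8,8a-octahydronaphthalene-1-carboxylate
Product: 17 methyl (1R,4aR,7R,8aR)-7-[(tert-butyldimethylsilyl)oxy]-2,5,5,8a-tetramethyl-1,4,4a,5,6,7,8,8a-octahydronaphthalene-1-carboxylate
Conditions: Pd(OAc)2 (5 mol %), PPh3, HCO2H, Bu3N, DMF, 60 °C
Reagents that add atoms: none
Why: Palladium-catalysed formate reduction of an enol triflate (oxidative addition, formate exchange, decarboxylation, reductive elimination) replaces the triflate by hydrogen without moving the C7–C8 double bond or touching the ester.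

Step 10
Reactants: 17 methyl (1R,4aR,7R,8aR)-7-[(tert-butyldimethylsilyl)oxy]-2,5,5,8a-tetramethyl-1,4,4a,5,6,7,8,8a-octahydronaphthalene-1-carboxylate
Product: 18 [(1R,4aR,7R,8aR)-7-[(tert-butyldimethylsilyl)oxy]-2,5,5,8a-tetramethyl-1,4,4a,5,6,7,8,8a-octahydronaphthalen-1-yl]methanol
Conditions: LiAlH4, Et2O, 0 °C
Reagents that add atoms: none
Why: Hydride reduction of the ester to the primary alcohol leaves the silyl ether and the trisubstituted alkene untouched.

Step 11
Reactants: 18 [(1R,4aR,7R,8aR)-7-[(tert-butyldimethylsilyl)oxy]-2,5,5,8a-tetramethyl-1,4,4a,5,6,7,8,8a-octahydronaphthalen-1-yl]methanol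
Product: 19 (1R,4aR,7R,8aR)-7-[(tert-butyldimethylsilyl)oxy]-2,5,5,8a-tetramethyl-1,4,4a,5,6,7,8,8a-octahydronaphthalene-1-carbaldehyde
Conditions: Dess–Martin periodinane, pyridine, CH2Cl2, 0 °C to rt
Reagents that add atoms: none
Why: The Dess–Martin oxidation is fast and nearly neutral, so the β,γ-unsaturated aldehyde should form without epimerisation at C9 or migration of the alkene into conjugation.

Step 12
Reactants: 19 (1R,4aR,7R,8aR)-7-[(tert-butyldimethylsilyl)oxy]-2,5,5,8a-tetramethyl-1,4,4a,5,6,7,8,8a-octahydronaphthalene-1-carbaldehyde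
Product: 20 tert-butyl{[(2R,4aR,8R,8aR)-8-ethenyl-4,4,7,8a-tetramethyl-1,2,3,4,4a,5,8,8a-octahydronaphthalen-2-yl]oxy}dimethylsilane
Conditions: Ph3PCH3Br, KN(SiMe3)2, THF, 0 °C; then 19, −78 °C to 0 °C
Reagents that add atoms: methyltriphenylphosphonium bromide, C[P+](c1ccccc1)(c1ccccc1)c1ccccc1.[Br-]
Why: Wittig methylenation with the non-stabilised ylide at low temperature should outpace enolisation of the hindered aldehyde, and the equatorial C9 configuration is in any case the stable one.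

Step 13
Reactants: 21 but-2-yn-1-ol
Product: 23 (2Z)-3-iodobut-2-en-1-ol, via cyclic alkenylalanate 22 (not isolated)
Conditions: NaAlH2(OCH2CH2OMe)2, THF, 0 °C to rt; then I2, −78 °C
Reagents that add atoms: iodine, [I][I]
Why: Hydroxyl-directed trans-hydroalumination of the propargylic alcohol places aluminium on C3 in a five-membered alanate, and iodinolysis with retention gives the (Z)-iodoalkenol.

Step 14
Reactants: 20 tert-butyl{[(2R,4aR,8R,8aR)-8-ethenyl-4,4,7,8a-tetramethyl-1,2,3,4,4a,5,8,8a-octahydronaphthalen-2-yl]oxy}dimethylsilane; 23 (2Z)-3-iodobut-2-en-1-ol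
Product: 25 (2Z)-5-[(1R,4aR,7R,8aR)-7-[(tert-butyldimethylsilyl)oxy]-2,5,5,8a-tetramethyl-1,4,4a,5,6,7,8,8a-octahydronaphthalen-1-yl]-3-methylpent-2-en-1-ol, via B-alkyl-9-BBN 24 (not isolated)
Conditions: 9-BBN, THF, 0 °C to rt; then 23, PdCl2(dppf) (5 mol %), AsPh3, Cs2CO3, DMF/H2O, rt
Reagents that add atoms: none
Why: In this B-alkyl Suzuki–Miyaura coupling 9-BBN hydroborates only the monosubstituted vinyl group at its terminus (C12), and the alkylborane couples with the alkenyl iodide with retention, so the (Z)-trisubstituted allylic alcohol is formed stereospecifically.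

Step 15
Reactants: 25 (2Z)-5-[(1R,4aR,7R,8aR)-7-[(tert-butyldimethylsilyl)oxy]-2,5,5,8a-tetramethyl-1,4,4a,5,6,7,8,8a-octahydronaphthalen-1-yl]-3-methylpent-2-en-1-ol
Product: 26 [(2R,3S)-3-{2-[(1R,4aR,7R,8aR)-7-[(tert-butyldimethylsilyl)oxy]-2,5,5,8a-tetramethyl-1,4,4a,5,6,7,8,8a-octahydronaphthalen-1-yl]ethyl}-3-methyloxiran-2-yl]methanol
Conditions: Ti(OiPr)4 (10 mol %), D-(−)-diethyl tartrate (12 mol %), t-BuOOH, 4 Å molecular sieves, CH2Cl2, −20 °C
Reagents that add atoms: tert-butyl hydroperoxide, CC(C)(C)OO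
Why: In the Sharpless asymmetric epoxidation only the allylic alcohol reacts (the ring alkene is inert), and for this (Z)-3,3-disubstituted, nerol-type substrate the D-tartrate should deliver oxygen to the face that makes C13 S, under reagent control and independent of the remote ring stereocentres.

Step 16
Reactants: 26 [(2R,3S)-3-{2-[(1R,4aR,7R,8aR)-7-[(tert-butyldimethylsilyl)oxy]-2,5,5,8a-tetramethyl-1,4,4a,5,6,7,8,8a-octahydronaphthalen-1-yl]ethyl}-3-methyloxiran-2-yl]methanol
Product: 28 (3S)-5-[(1R,4aR,7R,8aR)-7-[(tert-butyldimethylsilyl)oxy]-2,5,5,8a-tetramethyl-1,4,4a,5,6,7,8,8a-octahydronaphthalen-1-yl]-3-methylpent-1-en-3-ol, via epoxy iodide 27 (not isolated)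
Conditions: PPh3, I2, imidazole, THF, 0 °C; then Zn, AcOH, 0 °C to rt
Reagents that add atoms: none
Why: Appel iodination followed by zinc-mediated reductive β-elimination of the 2,3-epoxy iodide opens the epoxide to the tertiary allylic alcohol without touching the C13–O bond, so C13 stays S.

Step 17
Reactants: 28 (3S)-5-[(1R,4aR,7R,8aR)-7-[(tert-butyldimethylsilyl)oxy]-2,5,5,8a-tetramethyl-1,4,4a,5,6,7,8,8a-octahydronaphthalen-1-yl]-3-methylpent-1-en-3-ol
Product: 29 (2R,4aR,8R,8aR)-8-[(3S)-3-hydroxy-3-methylpent-4-en-1-yl]-4,4,7,8a-tetramethyl-1,2,3,4,4a,5,8,8a-octahydronaphthalen-2-ol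
Conditions: Bu4NF, THF, rt
Reagents that add atoms: none
Why: Fluoride-mediated desilylation frees the secondary C2 alcohol, and neither alkene nor the tertiary allylic alcohol is affected.

Step 18
Reactants: 29 (2R,4aR,8R,8aR)-8-[(3S)-3-hydroxy-3-methylpent-4-en-1-yl]-4,4,7,8a-tetramethyl-1,2,3,4,4a,5,8,8a-octahydronaphthalen-2-ol; 30 3-methylbut-2-enoic acid
Product: 31 (2R,4aR,8R,8aR)-8-[(3S)-3-hydroxy-3-methylpent-4-en-1-yl]-4,4,7,8a-tetramethyl-1,2,3,4,4a,5,8,8a-octahydronaphthalen-2-yl 3-methylbut-2-enoate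
Conditions: DCC, DMAP (cat.), CH2Cl2, 0 °C to rt
Reagents that add atoms: none
Why: In this Steglich esterification the activated acid acylates the unhindered equatorial secondary C2 alcohol, whereas the tertiary allylic C13 alcohol should not react, and the absence of a strong base avoids deconjugation of the senecioyl group.

Compound list
1 | 2,2-dimethylpent-4-enal | C=CCC(C)(C)C=O | starting material
2 | diethyl (2-oxobutyl)phosphonate | CCOP(=O)(CC(=O)CC)OCC | starting material
3 | (4E)-6,6-dimethylnona-4,8-dien-3-one | CCC(=O)/C=C/C(C)(C)CC=C | intermediate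
4 | (4E)-6,6-dimethyl-7-(1,2,4-trioxolan-3-yl)hept-4-en-3-one (secondary ozonide, ring carbon unspecified) | CCC(=O)/C=C/C(C)(C)CC1OCOO1 | intermediate (not isolated)
5 | (4E)-3,3-dimethyl-6-oxooct-4-enal | CCC(=O)/C=C/C(C)(C)CC=O | intermediate
6 | methyl 3-methylbut-2-enoate | COC(=O)C=C(C)C | starting material
7 | lithium 1-methoxy-3-methylbuta-1,3-dien-1-olate | C=C(C)C=C(OC)O[Li] | intermediate (not isolated)
8 | tert-butyl[(1-methoxy-3-methylbuta-1,3-dien-1-yl)oxy]dimethylsilane | C=C(C)C=C(OC)O[Si](C)(C)C(C)(C)C | intermediate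
9 | methyl (2E,5S,8E)-3,7,7-trimethyl-10-oxo-5-[(trichlorosilyl)oxy]dodeca-2,8-dienoate | COC(=O)/C=C(\C)C[C@H](O[Si](Cl)(Cl)Cl)CC(C)(C)/C=C/C(=O)CC | intermediate (not isolated)
10 | methyl (2E,5S,8E)-5-hydroxy-3,7,7-trimethyl-10-oxododeca-2,8-dienoate | COC(=O)/C=C(\C)C[C@H](O)CC(C)(C)/C=C/C(=O)CC | intermediate
11 | methyl (2E,5S,8E)-5-[(tert-butyldimethylsilyl)oxy]-3,7,7-trimethyl-10-oxododeca-2,8-dienoate | COC(=O)/C=C(\C)C[C@H](O[Si](C)(C)C(C)(C)C)CC(C)(C)/C=C/C(=O)CC | intermediate (not isolated)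
12 | methyl (2E,5S,8E,10Z)-5,10-bis[(tert-butyldimethylsilyl)oxy]-3,7,7-trimethyldodeca-2,8,10-trienoate | COC(=O)/C=C(\C)C[C@H](O[Si](C)(C)C(C)(C)C)CC(C)(C)/C=C/C(O[Si](C)(C)C(C)(C)C)=C/C | intermediate
13 | methyl (1R,2S,4aR,7R,8aR)-3,7-bis[(tert-butyldimethylsilyl)oxy]-2,5,5,8a-tetramethyl-1,2,4a,5,6,7,8,8a-octahydronaphthalene-1-carboxylate (trans-fused; ester cis to the angular methyl and to the C8 methyl; C2 silyloxy trans to the angular methyl) | COC(=O)[C@@H]1[C@H](C)C(O[Si](C)(C)C(C)(C)C)=C[C@@H]2C(C)(C)C[C@@H](O[Si](C)(C)C(C)(C)C)C[C@@]12C | intermediate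
14 | methyl (1R,2S,4aR,7R,8aR)-7-[(tert-butyldimethylsilyl)oxy]-2,5,5,8a-tetramethyl-3-oxodecahydronaphthalene-1-carboxylate (C8 methyl axial) | COC(=O)[C@@H]1[C@H](C)C(=O)C[C@@H]2C(C)(C)C[C@@H](O[Si](C)(C)C(C)(C)C)C[C@@]12C | intermediate (not isolated)
15 | methyl (1R,2R,4aR,7R,8aR)-7-[(tert-butyldimethylsilyl)oxy]-2,5,5,8a-tetramethyl-3-oxodecahydronaphthalene-1-carboxylate (C8 methyl equatorial) | COC(=O)[C@@H]1[C@@H](C)C(=O)C[C@@H]2C(C)(C)C[C@@H](O[Si](C)(C)C(C)(C)C)C[C@@]12C | intermediate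
16 | methyl (1S,4aR,7R,8aR)-7-[(tert-butyldimethylsilyl)oxy]-2,5,5,8a-tetramethyl-3-{[(trifluoromethyl)sulfonyl]oxy}-1,4,4a,5,6,7,8,8a-octahydronaphthalene-1-carboxylate | COC(=O)[C@@H]1C(C)=C(OS(=O)(=O)C(F)(F)F)C[C@@H]2C(C)(C)C[C@@H](O[Si](C)(C)C(C)(C)C)C[C@@]12C | intermediate
17 | methyl (1R,4aR,7R,8aR)-7-[(tert-butyldimethylsilyl)oxy]-2,5,5,8a-tetramethyl-1,4,4a,5,6,7,8,8a-octahydronaphthalene-1-carboxylate | COC(=O)[C@@H]1C(C)=CC[C@@H]2C(C)(C)C[C@@H](O[Si](C)(C)C(C)(C)C)C[C@@]12C | intermediate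
18 | [(1R,4aR,7R,8aR)-7-[(tert-butyldimethylsilyl)oxy]-2,5,5,8a-tetramethyl-1,4,4a,5,6,7,8,8a-octahydronaphthalen-1-yl]methanol | OC[C@@H]1C(C)=CC[C@@H]2C(C)(C)C[C@@H](O[Si](C)(C)C(C)(C)C)C[C@@]12C | intermediate
19 | (1R,4aR,7R,8aR)-7-[(tert-butyldimethylsilyl)oxy]-2,5,5,8a-tetramethyl-1,4,4a,5,6,7,8,8a-octahydronaphthalene-1-carbaldehyde | O=C[C@@H]1C(C)=CC[C@@H]2C(C)(C)C[C@@H](O[Si](C)(C)C(C)(C)C)C[C@@]12C | intermediate
20 | tert-butyl{[(2R,4aR,8R,8aR)-8-ethenyl-4,4,7,8a-tetramethyl-1,2,3,4,4a,5,8,8a-octahydronaphthalen-2-yl]oxy}dimethylsilane | C=C[C@@H]1C(C)=CC[C@@H]2C(C)(C)C[C@@H](O[Si](C)(C)C(C)(C)C)C[C@@]12C | intermediate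
21 | but-2-yn-1-ol | CC#CCO | starting material
22 | sodium 2,2-bis(2-methoxyethoxy)-3-methyl-2,5-dihydro-1,2-oxaluminol-2-uide | CC1=CCO[Al-]1(OCCOC)OCCOC.[Na+] | intermediate (not isolated)
23 | (2Z)-3-iodobut-2-en-1-ol | C/C(I)=C/CO | intermediate
24 | 9-{2-[(1R,4aR,7R,8aR)-7-[(tert-butyldimethylsilyl)oxy]-2,5,5,8a-tetramethyl-1,4,4a,5,6,7,8,8a-octahydronaphthalen-1-yl]ethyl}-9-borabicyclo[3.3.1]nonane | B1(CC[C@@H]2C(C)=CC[C@@H]3C(C)(C)C[C@@H](O[Si](C)(C)C(C)(C)C)C[C@@]23C)C2CCCC1CCC2 | intermediate (not isolated)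
25 | (2Z)-5-[(1R,4aR,7R,8aR)-7-[(tert-butyldimethylsilyl)oxy]-2,5,5,8a-tetramethyl-1,4,4a,5,6,7,8,8a-octahydronaphthalen-1-yl]-3-methylpent-2-en-1-ol | C/C(CC[C@@H]1C(C)=CC[C@@H]2C(C)(C)C[C@@H](O[Si](C)(C)C(C)(C)C)C[C@@]12C)=C/CO | intermediate
26 | [(2R,3S)-3-{2-[(1R,4aR,7R,8aR)-7-[(tert-butyldimethylsilyl)oxy]-2,5,5,8a-tetramethyl-1,4,4a,5,6,7,8,8a-octahydronaphthalen-1-yl]ethyl}-3-methyloxiran-2-yl]methanol | OC[C@H]1O[C@@]1(C)CC[C@@H]2C(C)=CC[C@@H]3C(C)(C)C[C@@H](O[Si](C)(C)C(C)(C)C)C[C@@]23C | intermediate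
27 | tert-butyl{[(2R,4aR,8R,8aR)-8-{2-[(2S,3S)-3-(iodomethyl)-2-methyloxiran-2-yl]ethyl}-4,4,7,8a-tetramethyl-1,2,3,4,4a,5,8,8a-octahydronaphthalen-2-yl]oxy}dimethylsilane | IC[C@H]1O[C@@]1(C)CC[C@@H]2C(C)=CC[C@@H]3C(C)(C)C[C@@H](O[Si](C)(C)C(C)(C)C)C[C@@]23C | intermediate (not isolated)
28 | (3S)-5-[(1R,4aR,7R,8aR)-7-[(tert-butyldimethylsilyl)oxy]-2,5,5,8a-tetramethyl-1,4,4a,5,6,7,8,8a-octahydronaphthalen-1-yl]-3-methylpent-1-en-3-ol | C=C[C@@](C)(O)CC[C@@H]1C(C)=CC[C@@H]2C(C)(C)C[C@@H](O[Si](C)(C)C(C)(C)C)C[C@@]12C | intermediate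
29 | (2R,4aR,8R,8aR)-8-[(3S)-3-hydroxy-3-methylpent-4-en-1-yl]-4,4,7,8a-tetramethyl-1,2,3,4,4a,5,8,8a-octahydronaphthalen-2-ol | C=C[C@@](C)(O)CC[C@@H]1C(C)=CC[C@@H]2C(C)(C)C[C@@H](O)C[C@@]12C | intermediate
30 | 3-methylbut-2-enoic acid | CC(C)=CC(=O)O | starting material
31 | (2R,4aR,8R,8aR)-8-[(3S)-3-hydroxy-3-methylpent-4-en-1-yl]-4,4,7,8a-tetramethyl-1,2,3,4,4a,5,8,8a-octahydronaphthalen-2-yl 3-methylbut-2-enoate (labdane positions 2R,5R,9R,10R,13S) | C=C[C@@](C)(O)CC[C@@H]1C(C)=CC[C@@H]2C(C)(C)C[C@@H](OC(=O)C=C(C)C)C[C@@]12C | target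

Total step count: 18. Longest linear sequence: 16 steps (steps 1, 2, 4–12 and 14–18, from 1 to 31).

Steps most likely to fail

1. Step 6. The cycloaddition may be too slow at temperatures the silyl enol ether tolerates, or endo/exo discrimination may be poor, because a trisubstituted ester dienophile must form a quaternary centre and the donor-substituted diene terminus is tied to the ester α-carbon. The fallback sets out from 12 and comes back at 20; it replaces ester activation by aldehyde activation, which allows a Lewis-acid-promoted cycloaddition at low temperature. Reduction of 12 with i-Bu2AlH (CH2Cl2, −78 °C) should give (2E,5S,8E,10Z)-5,10-bis[(tert-butyldimethylsilyl)oxy]-3,7,7-trimethyldodeca-2,8,10-trien-1-ol F1. MnO2 oxidation then gives the corresponding trienal F2. Treatment with Me2AlCl (CH2Cl2, −78 °C) should close both rings to the aldehyde cycloadduct F3. Wittig methylenation gives the ethenyl silyl enol ether F4, and Bu4NF releases the ethenyl ketone F5 with the C8 methyl equatorial. Tf2O with 2,6-di-tert-butyl-4-methylpyridine gives the ethenyl enol triflate F6, and Pd(OAc)2/PPh3/HCO2H/Bu3N reduction delivers 20.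

2. Step 8. Regiocontrol may be lost in the enolisation, proton loss from C6 competing with loss from C8, which would place the alkene at C6–C7 after reduction. The fallback sets out from 15 and comes back at 16; it separates equilibration from triflation. Me3SiI with (Me3Si)2NH (CH2Cl2, rt) equilibrates the silyl enol ethers and should give the more substituted trimethylsilyl enol ether F7. This is converted regiospecifically into 16 with PhNTf2 and CsF in 1,2-dimethoxyethane.

3. Step 4. Enantiofacial discrimination or turnover may be insufficient with a β-quaternary aliphatic aldehyde that also carries an enone. The fallback sets out from 5 and comes back at 11; it replaces catalyst control by auxiliary control and builds the enoate stepwise. A tin-mediated acetate aldol addition of N-acetyl-(4R)-4-isopropyl-1,3-thiazolidine-2-thione (Sn(OTf)2, N-ethylpiperidine, CH2Cl2, −78 °C) to 5 gives the aldol adduct F8. Silylation (t-BuMe2SiOTf, 2,6-lutidine) gives the silyl ether F9. Displacement of the auxiliary with potassium methyl malonate, MgCl2 and imidazole, with decarboxylation, gives the β-keto ester F10. NaH and PhNTf2 convert the chelated enolate into the (Z)-enol triflate F11. Palladium-catalysed methylation with trimethylboroxine (Pd(PPh3)4, K2CO3, dioxane) proceeds with retention to 11, here isolated, which is enol-silylated to 12 as in step 5.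

Further compounds
F1 | step 6 | (2E,5S,8E,10Z)-5,10-bis[(tert-butyldimethylsilyl)oxy]-3,7,7-trimethyldodeca-2,8,10-trien-1-ol | OC/C=C(\C)C[C@H](O[Si](C)(C)C(C)(C)C)CC(C)(C)/C=C/C(O[Si](C)(C)C(C)(C)C)=C/C
F2 | step 6 | (2E,5S,8E,10Z)-5,10-bis[(tert-butyldimethylsilyl)oxy]-3,7,7-trimethyldodeca-2,8,10-trienal | O=C/C=C(\C)C[C@H](O[Si](C)(C)C(C)(C)C)CC(C)(C)/C=C/C(O[Si](C)(C)C(C)(C)C)=C/C
F3 | step 6 | (1R,2S,4aR,7R,8aR)-3,7-bis[(tert-butyldimethylsilyl)oxy]-2,5,5,8a-tetramethyl-1,2,4a,5,6,7,8,8a-octahydronaphthalene-1-carbaldehyde | O=C[C@@H]1[C@H](C)C(O[Si](C)(C)C(C)(C)C)=C[C@@H]2C(C)(C)C[C@@H](O[Si](C)(C)C(C)(C)C)C[C@@]12C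
F4 | step 6 | 1-ethenyl analogue of 13 (ethenyl in place of the methyl ester) | C=C[C@@H]1[C@H](C)C(O[Si](C)(C)C(C)(C)C)=C[C@@H]2C(C)(C)C[C@@H](O[Si](C)(C)C(C)(C)C)C[C@@]12C
F5 | step 6 | 1-ethenyl analogue of 15 (ethenyl ketone, C8 methyl equatorial) | C=C[C@@H]1[C@@H](C)C(=O)C[C@@H]2C(C)(C)C[C@@H](O[Si](C)(C)C(C)(C)C)C[C@@]12C
F6 | step 6 | 1-ethenyl analogue of 16 (ethenyl C7–C8 enol triflate) | C=C[C@@H]1C(C)=C(OS(=O)(=O)C(F)(F)F)C[C@@H]2C(C)(C)C[C@@H](O[Si](C)(C)C(C)(C)C)C[C@@]12C
F7 | step 8 | methyl (1S,4aR,7R,8aR)-7-[(tert-butyldimethylsilyl)oxy]-2,5,5,8a-tetramethyl-3-[(trimethylsilyl)oxy]-1,4,4a,5,6,7,8,8a-octahydronaphthalene-1-carboxylate | COC(=O)[C@@H]1C(C)=C(O[Si](C)(C)C)C[C@@H]2C(C)(C)C[C@@H](O[Si](C)(C)C(C)(C)C)C[C@@]12C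
F8 | step 4 | (3R,6E)-3-hydroxy-1-[(4R)-4-isopropyl-2-thioxo-1,3-thiazolidin-3-yl]-5,5-dimethyldec-6-ene-1,8-dione | CCC(=O)/C=C/C(C)(C)C[C@@H](O)CC(=O)N1[C@H](C(C)C)CSC1=S
F9 | step 4 | (3R,6E)-3-[(tert-butyldimethylsilyl)oxy]-1-[(4R)-4-isopropyl-2-thioxo-1,3-thiazolidin-3-yl]-5,5-dimethyldec-6-ene-1,8-dione | CCC(=O)/C=C/C(C)(C)C[C@@H](O[Si](C)(C)C(C)(C)C)CC(=O)N1[C@H](C(C)C)CSC1=S
F10 | step 4 | methyl (5R,8E)-5-[(tert-butyldimethylsilyl)oxy]-7,7-dimethyl-3,10-dioxododec-8-enoate | CCC(=O)/C=C/C(C)(C)C[C@@H](O[Si](C)(C)C(C)(C)C)CC(=O)CC(=O)OC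
F11 | step 4 | methyl (2Z,5R,8E)-5-[(tert-butyldimethylsilyl)oxy]-7,7-dimethyl-10-oxo-3-{[(trifluoromethyl)sulfonyl]oxy}dodeca-2,8-dienoate | COC(=O)/C=C(\OS(=O)(=O)C(F)(F)F)C[C@H](O[Si](C)(C)C(C)(C)C)CC(C)(C)/C=C/C(=O)CC
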